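**Plan**
1. Retrosynthesis: both ester C6–O bonds are cut first (Mitsunobu, inversion), giving two molecules of 6-epi-incarvilline and an O-protected α-truxillic diacid; the cyclobutane is then cut into two ferulic acid units ([2+2]).
2. In the bicyclic amine (locants C1, N2, C3, C4, C4a, C5, C6, C7, C7a) the carbocycle C4a–C5–C6–C7–C7a bears its oxygen on C6 between C5H2 and C7H(CH3). At the ketone level with a C4a=C5 double bond it is a cyclopentenone fused to the N2 ring, the retron of an intramolecular Pauson–Khand reaction. It is cut at C5–C6, C6–C7 and C4a–C7a to an acyclic enyne with the tether C4–C3–N2–C1.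
3. Forward: amine alkylation, carbamate, aldehyde, alkyne (enyne 6); the Pauson–Khand step closes first the six-membered N ring (C4a–C7a) and last the five-membered ring (C5–C6); hydrogenation and LiAlH4 give 11. Ferulic acid is tosylated and photodimerised in the crystal to 14; 14 and two molecules of 11 are joined, and the tosylates are removed.
4. Stereochemistry: C4 is bought in ((R)-3-bromo-2-methylpropan-1-ol). It sets C7a in the cyclisation, the (E)-alkene sets C7, hydrogenation sets C4a, and hydride reduction followed by Mitsunobu inversion sets C6. The cyclobutane centres come from head-to-tail crystal packing.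

Key step: step 5

Remark: (E)-but-2-en-1-amine is taken as geometrically pure. Any (Z) material would only lead to the C7 epimer of 8, which can be corrected after step 6 because C7 is α to the ketone.

**Step 1**
Reactants: 1 (2R)-3-bromo-2-methylpropan-1-ol; 2 (2E)-but-2-en-1-amine
Product: 3 (2S)-3-{[(2E)-but-2-en-1-yl]amino}-2-methylpropan-1-ol
Conditions: 2 (3 equiv), K2CO3, MeCN, 60 °C
Reagents that add atoms: none
Why: SN2 N-alkylation of the primary amine by the primary bromide, with excess amine to suppress dialkylation; the stereocentre is untouched, and its descriptor changes from R to S only because CH2N ranks below CH2OH.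

**Step 2**
Reactants: 3 (2S)-3-{[(2E)-but-2-en-1-yl]amino}-2-methylpropan-1-ol
Product: 4 methyl [(2E)-but-2-en-1-yl][(2S)-3-hydroxy-2-methylpropyl]carbamate
Conditions: ClCO2Me (1.05 equiv), NaHCO3, CH2Cl2/H2O, 0 °C
Reagents that add atoms: methyl chloroformate, COC(=O)Cl
Why: Schotten–Baumann N-acylation, selective for the secondary amine over the primary alcohol; the carbamate removes the basicity that would interfere with cobalt in step 5 and is the masked N-methyl group.

**Step 3**
Reactants: 4 methyl [(2E)-but-2-en-1-yl][(2S)-3-hydroxy-2-methylpropyl]carbamate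
Product: 5 methyl [(2E)-but-2-en-1-yl][(2S)-2-methyl-3-oxopropyl]carbamate
Conditions: Dess–Martin periodinane (1.2 equiv), CH2Cl2, 0 °C → rt; used crude
Reagents that add atoms: none
Why: Dess–Martin oxidation of the primary alcohol under neutral conditions, chosen so that the α-stereocentre of the aldehyde is not enolised.

**Step 4**
Reactants: 5 methyl [(2E)-but-2-en-1-yl][(2S)-2-methyl-3-oxopropyl]carbamate
Product: 6 methyl [(2E)-but-2-en-1-yl][(2R)-2-methylbut-3-yn-1-yl]carbamate
Conditions: dimethyl (1-diazo-2-oxopropyl)phosphonate (1.3 equiv), K2CO3 (2 equiv), MeOH, 0 °C → rt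
Reagents that add atoms: dimethyl (1-diazo-2-oxopropyl)phosphonate (Ohira–Bestmann reagent), CC(=O)C(=[N+]=[N-])P(=O)(OC)OC
Why: Seyferth–Gilbert homologation in the Ohira–Bestmann variant, in which the diazomethylphosphonate anion adds to the aldehyde and loss of phosphate and N2 with a 1,2-hydride shift gives the terminal alkyne; α-branched aldehydes of this kind should keep their configuration at 0 °C, and the methyl carbamate cannot transesterify in methanol.

**Step 5**
Reactants: 6 methyl [(2E)-but-2-en-1-yl][(2R)-2-methylbut-3-yn-1-yl]carbamate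
Product: 8 methyl (4R,7S,7aS)-4,7-dimethyl-6-oxo-1,3,4,6,7,7a-hexahydro-2H-cyclopenta[c]pyridine-2-carboxylate, via hexacarbonyldicobalt alkyne complex 7 (not isolated)
Conditions: Co2(CO)8 (1.1 equiv), CH2Cl2, rt; then N-methylmorpholine N-oxide (6 equiv), 0 °C → rt
Reagents that add atoms: dicobalt octacarbonyl (source of the C6 carbonyl), O=C=[Co](=C=O)(=C=O)(=C=O)[Co](=C=O)(=C=O)(=C=O)=C=O
Why: Intramolecular Pauson–Khand reaction of an N-tethered 1,7-enyne, a known reaction type for homopropargyl/allyl carbamates and sulfonamides. The alkyne is bound as its Co2(CO)6 complex 7, the N-oxide removes a CO ligand as CO2, the (E)-alkene inserts into the Co–C4a bond (C4a–C7a, six-membered ring closed in a 6-exo sense), CO inserts into the new Co–C7 bond (C6–C7), and reductive elimination joins the acyl carbon C6 to the vinyl carbon C5, the former alkyne CH, which closes the five-membered ring as the cyclopentenone (formal [2+2+1]). C7a is controlled by C4: the tether should fold in a chair-like transition state with the C4 methyl group equatorial (a terminal alkyne exerts no allylic strain against this), which places H4 and H7a on the same face. C7 follows from suprafacial addition to the (E)-double bond, so that its methyl group ends trans to C1. Regiochemistry is fixed by the tether, since only the distal alkyne and alkene carbons can reach the CO, and the carbamate keeps nitrogen from binding cobalt. The selectivity the step needs is diastereofacial selectivity at the alkene, which the equatorial preference of the single C4 substituent is expected to secure.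

**Step 6**
Reactants: 8 methyl (4R,7S,7aS)-4,7-dimethyl-6-oxo-1,3,4,6,7,7a-hexahydro-2H-cyclopenta[c]pyridine-2-carboxylate
Product: 9 methyl (4R,4aS,7S,7aR)-4,7-dimethyl-6-oxooctahydro-2H-cyclopenta[c]pyridine-2-carboxylate
Conditions: H2 (1 atm), 10% Pd/C, EtOAc, rt
Reagents that add atoms: none
Why: Heterogeneous hydrogenation of the enone, in which H2 should add to C4a=C5 from the face of H7a, opposite to the C1 methylene on C7a, to give the cis ring fusion (4aS); C7 is α to the ketone and already has its methyl group in the more stable position trans to C1, so a C7 epimer can be converged with base (DBU).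

**Step 7**
Reactants: 9 methyl (4R,4aS,7S,7aR)-4,7-dimethyl-6-oxooctahydro-2H-cyclopenta[c]pyridine-2-carboxylate
Product: 11 6-epi-incarvilline [(4R,4aS,6S,7S,7aR)-2,4,7-trimethyloctahydro-1H-cyclopenta[c]pyridin-6-ol], via carbamate alcohol 10 (not isolated)
Conditions: LiAlH4 (4 equiv), THF, −78 °C → reflux; Fieser work-up
Reagents that add atoms: none
Why: Hydride reduction, in which the ketone should be attacked at low temperature from the convex face of the cis-fused bicycle, placing the hydroxyl group on the concave face trans to the C7 methyl group (6S), and the methyl carbamate is reduced to the N-methyl group on heating.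

**Step 8**
Reactants: 12 ferulic acid [(2E)-3-(4-hydroxy-3-methoxyphenyl)prop-2-enoic acid]
Product: 13 (2E)-3-{3-methoxy-4-[(4-methylbenzenesulfonyl)oxy]phenyl}prop-2-enoic acid
Conditions: TsCl (1.1 equiv), aq NaOH (2.2 equiv), THF, 0 °C → rt; then HCl to pH 2; recrystallise
Reagents that add atoms: 4-methylbenzenesulfonyl chloride, Cc1ccc(cc1)S(=O)(=O)Cl
Why: Schotten–Baumann O-sulfonylation of the phenoxide; the carboxylate gives no stable product in aqueous base, so only the aryl tosylate remains after acidification.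

**Step 9**
Reactants: 13 (2E)-3-{3-methoxy-4-[(4-methylbenzenesulfonyl)oxy]phenyl}prop-2-enoic acid (two molecules)
Product: 14 (1α,2α,3β,4β)-2,4-bis{3-methoxy-4-[(4-methylbenzenesulfonyl)oxy]phenyl}cyclobutane-1,3-dicarboxylic acid (α-truxillic configuration)
Conditions: crystalline powder, hν (high-pressure Hg lamp, Pyrex), rt, thin layer turned at intervals
Reagents that add atoms: none
Why: Topochemical [2+2] photocycloaddition in the crystal: if the acid packs in centrosymmetric head-to-tail pairs with parallel double bonds less than about 4.2 Å apart, the lattice fixes the regiochemistry and all four stereocentres and gives the centrosymmetric, achiral α-truxillic configuration.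

**Step 10**
Reactants: 14 the α-truxillic diacid bis-tosylate; 11 6-epi-incarvilline (2.2 equiv)
Product: 15 bis[(4R,4aS,6R,7S,7aR)-2,4,7-trimethyloctahydro-1H-cyclopenta[c]pyridin-6-yl] (1α,2α,3β,4β)-2,4-bis{3-methoxy-4-[(4-methylbenzenesulfonyl)oxy]phenyl}cyclobutane-1,3-dicarboxylate (O,O′-ditosylincarvillateine)
Conditions: PPh3 (3 equiv), DEAD (3 equiv), THF, 0 °C → rt
Reagents that add atoms: none
Why: Twofold Mitsunobu esterification, in which each carboxylate displaces the activated C6 oxygen of 11 by SN2 with inversion (6S to 6R), so that the ester oxygen ends cis to the C7 methyl group as in the target; the sulfonates keep the phenols from competing as nucleophiles.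

**Step 11**
Reactants: 15 O,O′-ditosylincarvillateine
Product: 16 incarvillateine (CNP0283097.2)
Conditions: 5% Na(Hg), Na2HPO4, MeOH, −10 → 0 °C
Reagents that add atoms: none
Why: Reductive cleavage of the aryl sulfonate S–O bonds by electron transfer from sodium amalgam; the phosphate buffer keeps the medium from becoming basic enough to transesterify the esters or epimerise the cyclobutane.

**Compound list**
1 | (2R)-3-bromo-2-methylpropan-1-ol | OC[C@@H](C)CBr | starting material
2 | (2E)-but-2-en-1-amine | NC/C=C/C | starting material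
3 | (2S)-3-{[(2E)-but-2-en-1-yl]amino}-2-methylpropan-1-ol | OC[C@@H](C)CNC/C=C/C | intermediate
4 | methyl [(2E)-but-2-en-1-yl][(2S)-3-hydroxy-2-methylpropyl]carbamate | OC[C@@H](C)CN(C(=O)OC)C/C=C/C | intermediate
5 | methyl [(2E)-but-2-en-1-yl][(2S)-2-methyl-3-oxopropyl]carbamate | O=C[C@@H](C)CN(C(=O)OC)C/C=C/C | intermediate
6 | methyl [(2E)-but-2-en-1-yl][(2R)-2-methylbut-3-yn-1-yl]carbamate | C#C[C@@H](C)CN(C(=O)OC)C/C=C/C | intermediate
7 | hexacarbonyldicobalt complex of the alkyne of 6 (C2Co2 tetrahedrane core) | [CH]12[Co]3(=C=O)(=C=O)(=C=O)[Co]1(=C=O)(=C=O)(=C=O)C23[C@@H](C)CN(C(=O)OC)C/C=C/C | intermediate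
8 | methyl (4R,7S,7aS)-4,7-dimethyl-6-oxo-1,3,4,6,7,7a-hexahydro-2H-cyclopenta[c]pyridine-2-carboxylate | O=C1C=C2[C@@H](CN(C(=O)OC)C[C@@H]2C)[C@@H]1C | intermediate
9 | methyl (4R,4aS,7S,7aR)-4,7-dimethyl-6-oxooctahydro-2H-cyclopenta[c]pyridine-2-carboxylate | O=C1C[C@@H]2[C@@H](CN(C(=O)OC)C[C@@H]2C)[C@@H]1C | intermediate
10 | methyl (4R,4aS,6S,7S,7aR)-6-hydroxy-4,7-dimethyloctahydro-2H-cyclopenta[c]pyridine-2-carboxylate | O[C@H]1C[C@@H]2[C@@H](CN(C(=O)OC)C[C@@H]2C)[C@@H]1C | intermediate
11 | 6-epi-incarvilline, (4R,4aS,6S,7S,7aR)-2,4,7-trimethyloctahydro-1H-cyclopenta[c]pyridin-6-ol | O[C@H]1C[C@@H]2[C@@H](CN(C)C[C@@H]2C)[C@@H]1C | intermediate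
12 | ferulic acid | COc1cc(/C=C/C(=O)O)ccc1O | starting material
13 | (2E)-3-{3-methoxy-4-[(4-methylbenzenesulfonyl)oxy]phenyl}prop-2-enoic acid | COc1cc(/C=C/C(=O)O)ccc1OS(=O)(=O)c1ccc(C)cc1 | intermediate
14 | (1α,2α,3β,4β)-2,4-bis{3-methoxy-4-[(4-methylbenzenesulfonyl)oxy]phenyl}cyclobutane-1,3-dicarboxylic acid | COc1cc([C@H]2[C@H](C(=O)O)[C@H](c3ccc(OS(=O)(=O)c4ccc(C)cc4)c(OC)c3)[C@H]2C(=O)O)ccc1OS(=O)(=O)c1ccc(C)cc1 | intermediate
15 | O,O′-ditosylincarvillateine | COc1cc([C@H]2[C@H](C(=O)O[C@@H]3C[C@@H]4[C@@H](CN(C)C[C@@H]4C)[C@@H]3C)[C@H](c3ccc(OS(=O)(=O)c4ccc(C)cc4)c(OC)c3)[C@H]2C(=O)O[C@@H]2C[C@@H]3[C@@H](CN(C)C[C@@H]3C)[C@@H]2C)ccc1OS(=O)(=O)c1ccc(C)cc1 | intermediate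
16 | incarvillateine | COc1cc([C@H]2[C@H](C(=O)O[C@@H]3C[C@@H]4[C@@H](CN(C)C[C@@H]4C)[C@@H]3C)[C@H](c3ccc(O)c(OC)c3)[C@H]2C(=O)O[C@@H]2C[C@@H]3[C@@H](CN(C)C[C@@H]3C)[C@@H]2C)ccc1O | target

**Step count**
Total: 11 steps. Longest linear sequence: 9 steps (steps 1–7, 10, 11).

**Steps most likely to fail**

Step 5. Insertion of the 1,2-disubstituted alkene of a 1,7-enyne into the cobalt–alkyne complex may be slow, so that alkyne oligomerisation and decomplexation compete, and the 1,3-induction from C4 may be incomplete. The fallback takes the C7 methyl group out of the cyclisation and introduces it by enolate alkylation. It sets out from 1: allylamine is alkylated to (2S)-2-methyl-3-(prop-2-en-1-ylamino)propan-1-ol F1, which is carried through the same carbamoylation, oxidation and homologation to the carbamate alcohol F2, the aldehyde F3 and the terminal-alkene enyne F4. The more reactive monosubstituted alkene of F4 should cyclise under the same cobalt conditions through its hexacarbonyldicobalt complex F5 to the C7-unsubstituted enone F6. Kinetic deprotonation at C7 (LDA, THF, −78 °C) and methylation with MeI from the face opposite C1 then give 8, where the route is rejoined.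

Step 10. The double esterification may stall at the mono-ester, or the activated alkoxyphosphonium ion may eliminate to a cyclopentene. The fallback separates inversion from ester formation and sets out from 11 and 14. Compound 11 is inverted with 4-nitrobenzoic acid, PPh3 and DIAD to incarvilline 4-nitrobenzoate F7, which is saponified (LiOH, THF/H2O) to incarvilline F8, the 6R alcohol. Diacid 14 is converted with oxalyl chloride and catalytic DMF into the diacid dichloride F9, and F8 (2.2 equiv) is acylated with F9 (Et3N, DMAP, CH2Cl2) with retention at C6 to give 15.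

Step 9. The crystal form obtained may lack the close head-to-tail stacking, so that the solid is photostable or only isomerises at the surface. The fallback changes the group that determines the lattice and sets out from 12. Ferulic acid is acetylated (Ac2O, pyridine) to 4-O-acetylferulic acid F10, whose crystals are irradiated to the 4,4′-diacetoxy-α-truxillic diacid F11. The acetates are hydrolysed (aq NaOH, then HCl) to the bis-phenol diacid F12, which is tosylated as in step 8 (TsCl, aq NaOH) to give 14.

**Further compounds**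
F1 | step 5 | (2S)-2-methyl-3-(prop-2-en-1-ylamino)propan-1-ol | OC[C@@H](C)CNCC=C
F2 | step 5 | methyl [(2S)-3-hydroxy-2-methylpropyl](prop-2-en-1-yl)carbamate | OC[C@@H](C)CN(C(=O)OC)CC=C
F3 | step 5 | methyl [(2S)-2-methyl-3-oxopropyl](prop-2-en-1-yl)carbamate | O=C[C@@H](C)CN(C(=O)OC)CC=C
F4 | step 5 | methyl [(2R)-2-methylbut-3-yn-1-yl](prop-2-en-1-yl)carbamate | C#C[C@@H](C)CN(C(=O)OC)CC=C
F5 | step 5 | hexacarbonyldicobalt complex of the alkyne of F4 | [CH]12[Co]3(=C=O)(=C=O)(=C=O)[Co]1(=C=O)(=C=O)(=C=O)C23[C@@H](C)CN(C(=O)OC)CC=C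
F6 | step 5 | methyl (4R,7aS)-4-methyl-6-oxo-1,3,4,6,7,7a-hexahydro-2H-cyclopenta[c]pyridine-2-carboxylate | O=C1C=C2[C@@H](CN(C(=O)OC)C[C@@H]2C)C1
F7 | step 10 | (4R,4aS,6R,7S,7aR)-2,4,7-trimethyloctahydro-1H-cyclopenta[c]pyridin-6-yl 4-nitrobenzoate | O=C(O[C@@H]1C[C@@H]2[C@@H](CN(C)C[C@@H]2C)[C@@H]1C)c1ccc(cc1)[N+](=O)[O-]
F8 | step 10 | incarvilline, (4R,4aS,6R,7S,7aR)-2,4,7-trimethyloctahydro-1H-cyclopenta[c]pyridin-6-ol | O[C@@H]1C[C@@H]2[C@@H](CN(C)C[C@@H]2C)[C@@H]1C
F9 | step 10 | (1α,2α,3β,4β)-2,4-bis{3-methoxy-4-[(4-methylbenzenesulfonyl)oxy]phenyl}cyclobutane-1,3-dicarbonyl dichloride | COc1cc([C@H]2[C@H](C(=O)Cl)[C@H](c3ccc(OS(=O)(=O)c4ccc(C)cc4)c(OC)c3)[C@H]2C(=O)Cl)ccc1OS(=O)(=O)c1ccc(C)cc1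
F10 | step 9 | (2E)-3-(4-acetoxy-3-methoxyphenyl)prop-2-enoic acid | COc1cc(/C=C/C(=O)O)ccc1OC(C)=O
F11 | step 9 | (1α,2α,3β,4β)-2,4-bis(4-acetoxy-3-methoxyphenyl)cyclobutane-1,3-dicarboxylic acid | COc1cc([C@H]2[C@H](C(=O)O)[C@H](c3ccc(OC(C)=O)c(OC)c3)[C@H]2C(=O)O)ccc1OC(C)=O
F12 | step 9 | (1α,2α,3β,4β)-2,4-bis(4-hydroxy-3-methoxyphenyl)cyclobutane-1,3-dicarboxylic acid | COc1cc([C@H]2[C@H](C(=O)O)[C@H](c3ccc(O)c(OC)c3)[C@H]2C(=O)O)ccc1O
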